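## Structural features

Atom numbering used throughout: C1 (carbinol carbon carrying C7), C2 (C=O), C3=C4, C5 (CHOH), C6 (CHOBz), C7 (CH2OBz).

The target is a monocyclic cyclohex-3-en-2-one with one exocyclic carbon, C7; the only other rings are the phenyl groups of the two benzoates on O7 and O6. C1 is a fully substituted carbinol, C2=O is conjugated with C3=C4, C5 is a free secondary allylic carbinol and C6 a secondary benzoate. The three stereocentres are contiguous, C1(R)–C6(S)–C5(R): O1 and O5 lie on one face, O6 and C7 on the other, so O1/O6 and O5/O6 are both trans. The fragile points are the benzoates next to free hydroxyls (acyl shifts O7→O1, O6→O5 and O6→O1 under base), the γ-hydroxy enone (loss of water and benzoic acid would give a phenol) and the tertiary α-ketol, so the closing steps must be neutral or acidic. The real difficulty is the quaternary stereocentre C1 in a defined relation to C6 and C5, together with four oxygens of which exactly two must end up acylated. The ring plus C7 is the carbon skeleton of benzoic acid; after 1,4-reduction and oxygenation at C1, that carbon sits on a mirror plane between two enantiotopic cis-alkenes (C2=C3 and C6=C5), each homoallylic to the C7 hydroxyl. The key step exploits this: a C7-hydroxyl-directed, ligand-controlled epoxidation of C5=C6 alone makes C1 stereogenic and fixes C5 and C6 in the same event.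

## Logic of the disconnections

**20 ⇒ 18 (through 19).** The O5–CH2Ar and O1–Si bonds are cut. Both free hydroxyls stay masked to the end so that neither can accept a migrating benzoyl group or start an elimination. The gain in simplicity is small. The forward step must unmask both without base: an oxidative ether cleavage, then fluoride-assisted desilylation in acid.

**18 ⇒ 15 + 16.** The C2–O bond is cut and the alkene is moved back from C3=C4 to C2=C3, with C4 as a methylene. The enone is the transposed oxidation product of a plain ring alkene. Because C1 has no hydrogen, an ene reaction can take hydrogen only from C4 and must put oxygen on C2. This removes the carbonyl and the sensitive γ-oxygenated enone. The forward step needs an ene reaction on a deactivated cis-alkene and dehydration of 17 without base damage.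

**15 ⇒ 13 + 14.** The two acyl C–O bonds at O6 and O7 are cut. Both benzoates then come from one reagent in one operation. This requires O5 and O1 to be already blocked, and the hindered O6 must still be acylated.

**13 ⇒ 11 + 12.** The C5–O ether bond is cut. The trans O5/O6 pair is the signature of backside opening of an oxirane, and O5 arrives already protected. The forward step needs attack at C5 rather than C6 and no ionisation at C1.

**11 ⇒ 9 + 10.** The C5–O and C6–O bonds are cut and the oxirane is opened. All three stereocentres disappear and 9 is achiral. The forward step needs selection of one of two enantiotopic alkenes, the face cis to C7, and a stop after one epoxidation.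

**9 ⇒ 8.** C7 is returned to the ester oxidation level. The ester is what makes C1–H acidic earlier in the route. The reduction must not let silicon move from O1 to O7.

**8 ⇒ 6 + 7.** The O1–Si bond is cut. The tertiary oxygen must be capped before the primary hydroxyl exists, so that later only O7 can bind a metal.

**6 ⇒ 4 + 5.** The C1–O bond is cut. C1 is the α-carbon of an ester flanked by two vinyl groups, so enolate oxidation is the natural way to form it. Oxygen must go to C1 and not to C3, and the ring must not aromatise.

**4 ⇒ 2 + 3, and 2 ⇒ 1.** The ester O–CH3 bond is cut, and then the two C–H bonds at C1 and C4 that a dissolving-metal reduction adds to the arene. This leaves an aromatic acid as the only carbon source for the ring and C7.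

## Other disconnections considered

**Alternative 1:** The cut is through the C1–O and C6–O bonds, with the ring already opened so that C2 and C5 are ester carbons. The substrate is the trisubstituted E-alkene A1 and the forward key step is an asymmetric dihydroxylation (OsO4 catalysis with a phthalazine-bridged cinchona ligand) giving diol A2.

- In its favour: the face selection follows a well-established empirical model, and syn addition to the E-alkene gives the O1/O6 relation of 20 directly. A1 is only a few steps from simple materials and no photochemistry is needed.
- Point where it is better: predictability of absolute configuration is better than for the desymmetrisation chosen here, which has no close substrate precedent.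
- Against it: the alkene carries two esters and an allylic benzoate, so osmylation should be slow. The basic medium puts a benzoate next to two new hydroxyls in A2, which invites acyl migration.
- Against it structurally: the ring is not made. The two ester carbons of A2 are nearly equivalent and must be told apart. C5 must still be created by a diastereoselective carbonyl addition. C3 and C4 must be added and joined, for example by ring-closing metathesis with a second-generation Grubbs catalyst.
- Comparison: it sets two stereocentres by a reagent-controlled [3+2] osmylation, whereas the chosen plan sets three by tethered oxygen transfer on a preformed ring. In step count it would be clearly longer.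

**Alternative 2:** The cut is through the C2–O and C5–O bonds, reading the 4-hydroxy enone as a rearranged 1,4-endoperoxide. The substrate is diene A3; the forward key step is a [4+2] cycloaddition of singlet oxygen giving A4, followed by a base-induced Kornblum–DeLaMare rearrangement to 20.

- In its favour: a 1,3-diene is far more reactive toward singlet oxygen than the isolated alkene of 15, and both oxygens arrive in one step. Neither O1 nor O5 needs protection.
- Points where it is better: reactivity in the photooxygenation, protecting-group count and length of the endgame (two steps instead of four).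
- Against it: the rearrangement must remove the hydrogen on C2 and not the one on C5. The C5 hydrogen is less hindered and is acidified by the adjacent benzoate-bearing carbon, so the isomer with the carbonyl at C5 is the expected competitor.
- Also against it: base is used when free hydroxyls sit next to benzoates and the product can eliminate. The facial selectivity relies on substrate bias at C1, where both faces are substituted.
- Also against it: A3 already contains C1 and C6, so this is an endgame and leaves the stereochemical problem unsolved. A3 would need its own asymmetric source, for instance isomerisation of 11 to the allylic alcohol.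
- Comparison: the carbocycle is the same. Mechanistically the cycloaddition is more dependable than an ene reaction, but the position of the carbonyl is guaranteed by mechanism in the chosen plan and not here.

**Alternative 3:** The cut is the C1–C2 bond, opening the ring to keto aldehyde A5. The forward key step is an intramolecular crossed benzoin reaction under a chiral triazolylidene carbene: the Breslow intermediate from the C2 aldehyde adds to the C1 ketone and gives α-ketol A6.

- In its favour: the quaternary carbinol and the C2 carbonyl form in one catalytic C–C bond formation, with no late oxidation and no photochemistry. C5 and C6 can be taken from the chiral pool. Aldehyde–ketone benzoin closures to six-membered rings are an established reaction type.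
- Points where it is equal or better: placing the carbonyl is better, and the security of the C5/C6 absolute configuration is equal or better.
- Against it: the acceptor ketone has an acyloxy group on each α-carbon. Under basic carbene conditions it can enolise, epimerise at C6, eliminate benzoate or pass benzoyl to the new alkoxide.
- Also against it: the C1 configuration needs the catalyst to be matched with the two existing stereocentres. A6 still lacks the C3=C4 double bond, so a dehydrogenation (for example Saegusa–Ito) next to a free tertiary hydroxyl and a desilylation remain.
- Comparison: A5 itself needs a multistep synthesis, so the sequence would be longer than the chosen plan, which needs five steps to reach 9. Alternative 3 builds a skeletal bond, whereas the chosen plan buys the whole skeleton and forms only C–O bonds.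

Key step: step 6

Assumption: which antipode of the bishydroxamic acid ligand selects the C5=C6 alkene cannot be assigned in advance for this substrate class; both are equally available, and the choice is made so that 11 is formed, with an MTPA-ester analysis of the product to show the sense.

## Route

Step 1
Reactants: 1 benzoic acid
Product: 2 cyclohexa-2,5-diene-1-carboxylic acid
Conditions: Na, NH3 (l), EtOH, −78 → −33 °C; NH4Cl; aq. HCl
Reagents that add atoms: none
Why: Birch reduction; the carboxylate directs protonation to C1 and C4, giving the unconjugated 1,4-diene, and no stereocentre is formed.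

Step 2
Reactants: 2 cyclohexa-2,5-diene-1-carboxylic acid; 3 iodomethane
Product: 4 methyl cyclohexa-2,5-diene-1-carboxylate
Conditions: MeI, KHCO3, DMF, rt
Reagents that add atoms: iodomethane (3), CI
Why: Carboxylate O-alkylation (SN2) under bicarbonate, mild enough that the doubly allylic C1–H is not removed and the skipped diene stays out of conjugation; the ester acidifies C1–H for the next step and is the latent C7 carbinol.

Step 3
Reactants: 4 methyl cyclohexa-2,5-diene-1-carboxylate; 5 3-phenyl-2-(phenylsulfonyl)oxaziridine
Product: 6 methyl 1-hydroxycyclohexa-2,5-diene-1-carboxylate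
Conditions: KN(SiMe3)2, THF, −78 °C; then 5, −78 °C; aq. NH4Cl
Reagents that add atoms: 3-phenyl-2-(phenylsulfonyl)oxaziridine (5), O=S(=O)(N1OC1c1ccccc1)c1ccccc1
Why: Electrophilic α-hydroxylation of an ester enolate with an N-sulfonyloxaziridine; the cross-conjugated potassium dienolate attacks the oxaziridine oxygen through C1, the position at which Birch-derived dienolates are alkylated, and the potassium counter-ion limits addition to the sulfonylimine by-product. C1 stays on the mirror plane, so 6 is achiral.

Step 4
Reactants: 6 methyl 1-hydroxycyclohexa-2,5-diene-1-carboxylate; 7 triethylsilyl trifluoromethanesulfonate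
Product: 8 methyl 1-[(triethylsilyl)oxy]cyclohexa-2,5-diene-1-carboxylate
Conditions: Et3SiOTf, 2,6-lutidine, CH2Cl2, −78 → 0 °C
Reagents that add atoms: triethylsilyl trifluoromethanesulfonate (7), CC[Si](CC)(CC)OS(=O)(=O)C(F)(F)F
Why: Silylation of a hindered tertiary alcohol needs the silyl triflate with a non-nucleophilic base; the ester on C1 disfavours ionisation of the doubly allylic C1–O bond. The triethylsilyl group is kept because a tertiary triethylsilyl ether is robust enough for the later steps, cannot bind a metal, and can still be removed at the end without base.

Step 5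
Reactants: 8 methyl 1-[(triethylsilyl)oxy]cyclohexa-2,5-diene-1-carboxylate
Product: 9 {1-[(triethylsilyl)oxy]cyclohexa-2,5-dien-1-yl}methanol (achiral)
Conditions: iBu2AlH (2.5 equiv), CH2Cl2, −78 → −20 °C; aq. potassium sodium tartrate
Reagents that add atoms: none
Why: Ester reduction by an aluminium hydride at low temperature; the aluminium alkoxide is a poor nucleophile toward silicon, which should prevent 1,4-migration of the silyl group from O1 to O7, and the neutral tartrate work-up avoids acid that could aromatise this arene-hydrate derivative.

Step 6
Reactants: 9 {1-[(triethylsilyl)oxy]cyclohexa-2,5-dien-1-yl}methanol; 10 cumene hydroperoxide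
Product: 11 [(1S,2R,6S)-2-[(triethylsilyl)oxy]-7-oxabicyclo[4.1.0]hept-3-en-2-yl]methanol (oxirane across C5–C6 on the face of the hydroxymethyl group, trans to the silyloxy group; C2=C3 intact)
Conditions: Hf(OtBu)4 (10 mol%), trans-N,N'-dihydroxy-N,N'-bis(diphenylacetyl)cyclohexane-1,2-diamine (12 mol%, single enantiomer as required for 11), cumene hydroperoxide (1.1 equiv), DMPU, 4 Å MS, toluene, 0 °C
Reagents that add atoms: cumene hydroperoxide (10), CC(C)(OO)c1ccccc1
Why: The C7 alkoxide of 9 and the cumyl peroxide bind the tetravalent hafnium centre that carries the C2-symmetric bishydroxamate, and the peroxide oxygen passes in a concerted transition state to the alkene held under the metal; the closest known reaction type is the Hf(OtBu)4- or Zr(OtBu)4-bishydroxamic acid epoxidation of homoallylic alcohols, run here as a desymmetrisation in the manner of divinyl carbinol epoxidations. The oxirane, the one ring formed, closes by [2+1] transfer of a single oxygen atom that forms C5–O and C6–O together, so the cis geometry of the ring alkene is carried into the epoxide. The configurations at C5 and C6 are set by intramolecular delivery through the C7–O–Hf tether, which reaches only the face cis to the hydroxymethyl group; the silyl ether blocks the other face and cannot bind the metal. C1 becomes stereogenic only because one of the two enantiotopic alkenes is chosen, and that choice is made by the chiral ligand. The step needs group selectivity, face selectivity and mono-epoxidation: the ligand supplies the first, the tether and silyl ether the second, and about one equivalent of hydroperoxide the third. A second epoxidation would consume mainly the minor enantiomer and so should raise rather than erode the enantiomeric purity. Low temperature, molecular sieves and the basic DMPU additive protect the doubly allylic C4 methylene and the acid-sensitive tertiary allylic silyl ether.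

Step 7
Reactants: 11 [(1S,2R,6S)-2-[(triethylsilyl)oxy]-7-oxabicyclo[4.1.0]hept-3-en-2-yl]methanol; 12 (4-methoxyphenyl)methanol
Product: 13 (1S,2R,6R)-2-(hydroxymethyl)-6-[(4-methoxyphenyl)methoxy]-2-[(triethylsilyl)oxy]cyclohex-3-en-1-ol (target numbering: C5 ether oxygen cis to O1, C6 hydroxyl trans to both)
Conditions: 4-MeOC6H4CH2OH (5 equiv), BF3·OEt2 (0.2 equiv), CH2Cl2, −40 → −10 °C; Et3N quench
Reagents that add atoms: (4-methoxyphenyl)methanol (12), COc1ccc(CO)cc1
Why: Lewis acid-catalysed alcoholysis of an epoxide (SN2, inversion); the alcohol attacks C5 from the face opposite the oxirane oxygen because C6 is neopentylic, is screened on that face by the silyl ether and is inductively deactivated by O1 and O7. C5 thus becomes R with its oxygen trans to O6 and already protected, while C6 keeps its configuration; the C7 hydroxyl lies on the oxirane face and cannot reach either carbon from the rear.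

Step 8
Reactants: 13 (1S,2R,6R)-2-(hydroxymethyl)-6-[(4-methoxyphenyl)methoxy]-2-[(triethylsilyl)oxy]cyclohex-3-en-1-ol; 14 benzoyl chloride
Product: 15 [(1R,5R,6S)-6-(benzoyloxy)-5-[(4-methoxyphenyl)methoxy]-1-[(triethylsilyl)oxy]cyclohex-2-en-1-yl]methyl benzoate
Conditions: BzCl (3 equiv), pyridine, DMAP (cat.), CH2Cl2, 0 °C → rt
Reagents that add atoms: benzoyl chloride (14), O=C(Cl)c1ccccc1
Why: DMAP-catalysed acylation of the primary O7 and the hindered secondary O6; O1 and O5 are blocked, so exactly the two benzoates of the target are installed and no stereocentre is touched.

Step 9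
Reactants: 15 [(1R,5R,6S)-6-(benzoyloxy)-5-[(4-methoxyphenyl)methoxy]-1-[(triethylsilyl)oxy]cyclohex-2-en-1-yl]methyl benzoate; 16 dioxygen
Product: 18 [(1R,5R,6S)-6-(benzoyloxy)-5-[(4-methoxyphenyl)methoxy]-2-oxo-1-[(triethylsilyl)oxy]cyclohex-3-en-1-yl]methyl benzoate, via C2 allylic hydroperoxide 17 (not isolated)
Conditions: O2, tetraphenylporphyrin (cat.), visible light, Ac2O, pyridine, DMAP (cat.), CH2Cl2, 0 °C
Reagents that add atoms: dioxygen (16), O=O
Why: Schenck ene reaction of singlet oxygen followed by dehydration of the allylic hydroperoxide in the same flask (O-acetylation, then Kornblum–DeLaMare-type elimination); C1 has no hydrogen, so hydrogen can be taken only from C4, which puts the new C–O bond on C2 and moves the alkene to C3=C4. Immediate conversion of 17 into the unreactive enone should prevent a second ene reaction, and the C2 configuration of 17 is lost in the ketone and so does not matter.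

Step 10
Reactants: 18 [(1R,5R,6S)-6-(benzoyloxy)-5-[(4-methoxyphenyl)methoxy]-2-oxo-1-[(triethylsilyl)oxy]cyclohex-3-en-1-yl]methyl benzoate
Product: 20 [(1R,5R,6S)-6-(benzoyloxy)-1,5-dihydroxy-2-oxocyclohex-3-en-1-yl]methyl benzoate, via 1-O-triethylsilyl enone 19 (not isolated)
Conditions: DDQ, MeCN/H2O (10:1), 0 °C; then 48% aq. HF added to the same flask (polypropylene), 0 °C → rt
Reagents that add atoms: none
Why: Oxidative cleavage of the 4-methoxybenzyl ether by DDQ (hydride abstraction, hydrolysis of the oxocarbenium ion), then fluoride-assisted cleavage of the tertiary silyl ether, which its electron-poor neighbours should make easier; both stages are non-basic, so benzoyl migration and β-elimination should not be triggered. The C1–O and C5–O bonds are not broken, so all three stereocentres are retained.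

## Compound list

1 | benzoic acid | OC(=O)c1ccccc1 | starting material
2 | cyclohexa-2,5-diene-1-carboxylic acid | OC(=O)C1C=CCC=C1 | intermediate
3 | iodomethane | CI | starting material
4 | methyl cyclohexa-2,5-diene-1-carboxylate | COC(=O)C1C=CCC=C1 | intermediate
5 | 3-phenyl-2-(phenylsulfonyl)oxaziridine (racemic) | O=S(=O)(N1OC1c1ccccc1)c1ccccc1 | starting material
6 | methyl 1-hydroxycyclohexa-2,5-diene-1-carboxylate | COC(=O)C1(O)C=CCC=C1 | intermediate
7 | triethylsilyl trifluoromethanesulfonate | CC[Si](CC)(CC)OS(=O)(=O)C(F)(F)F | starting material
8 | methyl 1-[(triethylsilyl)oxy]cyclohexa-2,5-diene-1-carboxylate | COC(=O)C1(O[Si](CC)(CC)CC)C=CCC=C1 | intermediate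
9 | {1-[(triethylsilyl)oxy]cyclohexa-2,5-dien-1-yl}methanol | CC[Si](CC)(CC)OC1(CO)C=CCC=C1 | intermediate
10 | cumene hydroperoxide | CC(C)(OO)c1ccccc1 | starting material
11 | [(1S,2R,6S)-2-[(triethylsilyl)oxy]-7-oxabicyclo[4.1.0]hept-3-en-2-yl]methanol | OC[C@]1(O[Si](CC)(CC)CC)C=CC[C@@H]2O[C@H]12 | intermediate
12 | (4-methoxyphenyl)methanol | COc1ccc(CO)cc1 | starting material
13 | (1S,2R,6R)-2-(hydroxymethyl)-6-[(4-methoxyphenyl)methoxy]-2-[(triethylsilyl)oxy]cyclohex-3-en-1-ol | OC[C@]1(O[Si](CC)(CC)CC)C=CC[C@@H](OCc2ccc(OC)cc2)[C@@H]1O | intermediate
14 | benzoyl chloride | O=C(Cl)c1ccccc1 | starting material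
15 | [(1R,5R,6S)-6-(benzoyloxy)-5-[(4-methoxyphenyl)methoxy]-1-[(triethylsilyl)oxy]cyclohex-2-en-1-yl]methyl benzoate | O=C(OC[C@]1(O[Si](CC)(CC)CC)C=CC[C@@H](OCc2ccc(OC)cc2)[C@@H]1OC(=O)c1ccccc1)c1ccccc1 | intermediate
16 | dioxygen (used as singlet oxygen) | O=O | starting material
17 | [(1R,5R,6S)-6-(benzoyloxy)-2-hydroperoxy-5-[(4-methoxyphenyl)methoxy]-1-[(triethylsilyl)oxy]cyclohex-3-en-1-yl]methyl benzoate (C2 epimers) | O=C(OC[C@]1(O[Si](CC)(CC)CC)C(OO)C=C[C@@H](OCc2ccc(OC)cc2)[C@@H]1OC(=O)c1ccccc1)c1ccccc1 | intermediate
18 | [(1R,5R,6S)-6-(benzoyloxy)-5-[(4-methoxyphenyl)methoxy]-2-oxo-1-[(triethylsilyl)oxy]cyclohex-3-en-1-yl]methyl benzoate | O=C(OC[C@]1(O[Si](CC)(CC)CC)C(=O)C=C[C@@H](OCc2ccc(OC)cc2)[C@@H]1OC(=O)c1ccccc1)c1ccccc1 | intermediate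
19 | [(1R,5R,6S)-6-(benzoyloxy)-5-hydroxy-2-oxo-1-[(triethylsilyl)oxy]cyclohex-3-en-1-yl]methyl benzoate | O=C(OC[C@]1(O[Si](CC)(CC)CC)C(=O)C=C[C@@H](O)[C@@H]1OC(=O)c1ccccc1)c1ccccc1 | intermediate
20 | [(1R,5R,6S)-6-(benzoyloxy)-1,5-dihydroxy-2-oxocyclohex-3-en-1-yl]methyl benzoate | O=C(OC[C@]1(O)C(=O)C=C[C@@H](O)[C@@H]1OC(=O)c1ccccc1)c1ccccc1 | target

## Step count and least certain steps

Total step count: 10. Longest linear sequence: 10 steps (1 to 20; the route is fully linear).

**Step 6 (key step).** The ligand may discriminate poorly between the two enantiotopic alkenes, since a cyclic substrate with a quaternary carbon between hydroxyl and alkenes is outside the tested range. Turnover may also be slow at the hindered alkoxide, a second epoxidation may occur, or the Lewis acid may induce loss of silanol with aromatisation.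
Fallback (from 9, returning at 11): hydroxyl-directed epoxidation with VO(acac)2 and tert-butyl hydroperoxide, known for homoallylic alcohols, should give the same relative configuration without enantiocontrol, that is 11 together with mirror-image epoxy alcohol F1. Steglich esterification of the mixture with (S)-2-methoxy-2-phenylacetic acid (DCC, DMAP) would give two diastereomers, methoxyphenylacetate of 11 F2 and methoxyphenylacetate of the mirror image F3, to be separated by chromatography or crystallisation. Reductive cleavage of F2 with iBu2AlH at −78 °C returns 11.

**Step 7.** The Lewis acid may trigger ionisation-driven side reactions before the alcohol captures the activated oxirane: ring contraction by a 1,2-shift from C1, loss or migration of the silyl group, and self-condensation of the benzylic alcohol. Attack at the wrong carbon is the lesser concern.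
Fallback (from 11, returning at 15): selective benzoylation of the primary hydroxyl (BzCl, pyridine, 0 °C) gives epoxy benzoate F4. Hydrolysis with water in large excess (cat. HClO4, THF/H2O, 0 °C), where the solvent itself is the nucleophile and attacks C5 with inversion, gives trans-diol F5. The less hindered C5 hydroxyl is etherified with 4-methoxybenzyl 2,2,2-trichloroacetimidate (cat. La(OTf)3, toluene) to give C5 ether F6, and benzoylation of the remaining C6 hydroxyl (BzCl, pyridine, DMAP) returns to 15.

**Step 9.** The ene reaction may be slow on a cis-disubstituted alkene that is deactivated by the allylic oxygen and flanked by the quaternary C1. Long irradiation would then bleach the sensitiser and oxidise the benzylic ether. The elimination of the peracetate at the hindered C2–H may also be incomplete.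
Fallback (from 15, returning at 18): epoxidation of C2=C3 with mCPBA gives epoxide F7 (either face serves). Opening at the less hindered C3 with PhSeNa, made from (PhSe)2 and NaBH4 in EtOH, gives hydroxy selenide F8. Oxidation with H2O2 and syn-elimination of the selenoxide away from the carbinol carbon gives allylic alcohol F9 with the C3=C4 double bond. Dess–Martin oxidation of the C2 hydroxyl gives 18.

**Step 3.** Oxygen transfer may occur at the γ-carbon (C3) of the cross-conjugated dienolate, the enolate may add to the sulfonylimine by-product, or the oxygenated diene may aromatise during work-up.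
Fallback (from 4, returning at 8): enolisation with LiN(iPr)2 and O-silylation with Et3SiCl in THF at −78 °C gives triethylsilyl ketene acetal F10. Rubottom oxidation with dimethyldioxirane in acetone at −78 °C epoxidises the electron-rich exocyclic double bond, which can deliver oxygen only to C1, and silyl transfer from the acetal oxygen to the new oxygen gives 8 directly, so the separate silylation is saved as well.

## Further compounds

F1 | step 6 | [(1R,2S,6R)-2-[(triethylsilyl)oxy]-7-oxabicyclo[4.1.0]hept-3-en-2-yl]methanol (mirror image of 11) | OC[C@@]1(O[Si](CC)(CC)CC)C=CC[C@H]2O[C@@H]12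
F2 | step 6 | [(1S,2R,6S)-2-[(triethylsilyl)oxy]-7-oxabicyclo[4.1.0]hept-3-en-2-yl]methyl (2S)-2-methoxy-2-phenylacetate | CO[C@H](C(=O)OC[C@]1(O[Si](CC)(CC)CC)C=CC[C@@H]2O[C@H]12)c1ccccc1
F3 | step 6 | [(1R,2S,6R)-2-[(triethylsilyl)oxy]-7-oxabicyclo[4.1.0]hept-3-en-2-yl]methyl (2S)-2-methoxy-2-phenylacetate | CO[C@H](C(=O)OC[C@@]1(O[Si](CC)(CC)CC)C=CC[C@H]2O[C@@H]12)c1ccccc1
F4 | step 7 | [(1S,2R,6S)-2-[(triethylsilyl)oxy]-7-oxabicyclo[4.1.0]hept-3-en-2-yl]methyl benzoate | O=C(OC[C@]1(O[Si](CC)(CC)CC)C=CC[C@@H]2O[C@H]12)c1ccccc1
F5 | step 7 | [(1R,5R,6S)-5,6-dihydroxy-1-[(triethylsilyl)oxy]cyclohex-2-en-1-yl]methyl benzoate | O=C(OC[C@]1(O[Si](CC)(CC)CC)C=CC[C@@H](O)[C@@H]1O)c1ccccc1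
F6 | step 7 | [(1R,5R,6S)-6-hydroxy-5-[(4-methoxyphenyl)methoxy]-1-[(triethylsilyl)oxy]cyclohex-2-en-1-yl]methyl benzoate | O=C(OC[C@]1(O[Si](CC)(CC)CC)C=CC[C@@H](OCc2ccc(OC)cc2)[C@@H]1O)c1ccccc1
F7 | step 9 | 2,3-epoxide of 15 (oxirane face not defined; C1, C5, C6 as in 15) | O=C(OC[C@]1(O[Si](CC)(CC)CC)C2OC2C[C@@H](OCc2ccc(OC)cc2)[C@@H]1OC(=O)c1ccccc1)c1ccccc1
F8 | step 9 | 2-hydroxy-3-(phenylselanyl) derivative of 15 (trans at C2/C3, mixture from both oxirane faces) | O=C(OC[C@]1(O[Si](CC)(CC)CC)C(O)C([Se]c2ccccc2)C[C@@H](OCc2ccc(OC)cc2)[C@@H]1OC(=O)c1ccccc1)c1ccccc1
F9 | step 9 | [(1S,5R,6S)-6-(benzoyloxy)-2-hydroxy-5-[(4-methoxyphenyl)methoxy]-1-[(triethylsilyl)oxy]cyclohex-3-en-1-yl]methyl benzoate (C2 epimers) | O=C(OC[C@]1(O[Si](CC)(CC)CC)C(O)C=C[C@@H](OCc2ccc(OC)cc2)[C@@H]1OC(=O)c1ccccc1)c1ccccc1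
F10 | step 3 | [(cyclohexa-2,5-dien-1-ylidene)(methoxy)methoxy]triethylsilane | COC(O[Si](CC)(CC)CC)=C1C=CCC=C1
A1 | alternative 1 | dimethyl (2E)-2-[(benzoyloxy)methyl]but-2-enedioate | COC(=O)/C=C(/C(=O)OC)COC(=O)c1ccccc1
A2 | alternative 1 | dimethyl (2R,3R)-2-[(benzoyloxy)methyl]-2,3-dihydroxybutanedioate | COC(=O)[C@@](O)(COC(=O)c1ccccc1)[C@@H](O)C(=O)OC
A3 | alternative 2 | [(1R,6S)-6-(benzoyloxy)-1-hydroxycyclohexa-2,4-dien-1-yl]methyl benzoate | O=C(OC[C@]1(O)C=CC=C[C@@H]1OC(=O)c1ccccc1)c1ccccc1
A4 | alternative 2 | endoperoxide of A3 bridging C2 and C5, peroxide cis to the C1 hydroxyl | O=C(OC[C@]1(O)[C@@H]2C=C[C@@H](OO2)[C@@H]1OC(=O)c1ccccc1)c1ccccc1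
A5 | alternative 3 | (3S,4R)-4-[(tert-butyldimethylsilyl)oxy]-2,7-dioxoheptane-1,3-diyl dibenzoate | O=CCC[C@@H](O[Si](C)(C)C(C)(C)C)[C@H](OC(=O)c1ccccc1)C(=O)COC(=O)c1ccccc1
A6 | alternative 3 | 3,4-dihydro-5-O-(tert-butyldimethylsilyl) derivative of 20 | O=C(OC[C@]1(O)C(=O)CC[C@@H](O[Si](C)(C)C(C)(C)C)[C@@H]1OC(=O)c1ccccc1)c1ccccc1
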